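**Retrosynthetic overview**

1. Endgame: the phenol acetate, the C3 tertiary alcohol (Markovnikov hydration of a C2=C3 cyclopentene from the convex face), the C4 aroyl ester and the C4 carbinol lead back to a cis-fused bicyclic β,γ-unsaturated C4 ketone that already carries the C8 isovalerate.
2. Key disconnection: the cyclopentene is cut at C1–C2 and C3–C3a, giving a ring-fused cyclopropyl ketone (cyclopropane C1/C3a/C8a on the cycloheptenone) and 3-methylbut-1-yne; forward, an SmI2-catalysed ketyl radical-relay [3+2] union driven by opening of the cyclopropane.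
3. Enabling feature: the cyclopentane shares the C3a–C8a bond with the cycloheptene, and the C4 oxygen sits on the seven-membered-ring carbon next to C3a. At the ketone level, C4=O is conjugated with a cyclopropane fused across C3a–C8a, whose external C1–C3a bond is aligned with the carbonyl while C1 stays bonded to the quaternary C8a.
4. The cycloheptene is closed by ring-closing metathesis (C6=C7) on a cis-1,2-disubstituted 1-methylcyclopropane made by enantioselective intramolecular cyclopropanation of 2-methylallyl diazoacetate. The cyclopropane controls C8 (ring reduction) and, through the cis fusion, C3a, C4 and C3.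
5. Ring order: cyclopropane (temporary, consumed in the key step), then the seven-membered ring, then the five-membered ring last.

Key step: step 15

Locants C1–C8a are the azulene locants of the target (C3 carbinol, C3a ring-fusion CH, C4 aroyloxy carbon, C6=C7 alkene, C8 isovaleryloxy carbon, C8a quaternary carbon) and are used for the corresponding atoms of all intermediates.

Assumption: the sense of induction of the dirhodium carboxamidate in step 3 is taken to follow that of allyl diazoacetate (S-configured ligands give the (1R,5S) lactone), so the R-configured catalyst is specified for the (1S,5R) lactone; if the sense is opposite for the 2-methylallyl ester, the S-configured catalyst is used.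

**Route**

Step 1
Reactants: 1 2-methylprop-2-en-1-ol; 2 bromoacetyl bromide
Product: 3 2-methylprop-2-en-1-yl bromoacetate
Conditions: NaHCO3, MeCN, 0 °C
Reagents that add atoms: bromoacetyl bromide (2), BrCC(=O)Br
Why: O-acylation of the primary alcohol by the acyl bromide (esterification), the bicarbonate taking up HBr while the alkyl bromide is kept for step 2.

Step 2
Reactants: 3 2-methylprop-2-en-1-yl bromoacetate; 4 N,N'-ditosylhydrazine
Product: 5 2-methylprop-2-en-1-yl diazoacetate
Conditions: 4 (2 equiv), DBU (5 equiv), THF, 0 °C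
Reagents that add atoms: N,N'-ditosylhydrazine (4), Cc1ccc(cc1)S(=O)(=O)NNS(=O)(=O)c1ccc(C)cc1
Why: diazoacetate synthesis by the ditosylhydrazine method, in which N-alkylation by the bromoacetate is followed by two base-induced sulfinate eliminations.

Step 3
Reactants: 5 2-methylprop-2-en-1-yl diazoacetate
Product: 6 (1S,5R)-5-methyl-3-oxabicyclo[3.1.0]hexan-2-one
Conditions: Rh2(4R-MPPIM)4 (dirhodium tetrakis[methyl (4R)-2-oxo-1-(3-phenylpropanoyl)imidazolidine-4-carboxylate], 1 mol %), CH2Cl2, reflux, slow addition of 5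
Reagents that add atoms: none
Why: enantioselective intramolecular cyclopropanation of an allylic diazoacetate by a chiral dirhodium carboxamidate carbene, in which the lactone tether enforces the cis relation of the two carbon arms and the catalyst selects the alkene face, setting both cyclopropane stereocentres (later C3a and C8a; the cyclopropane CH2 is the later C1).

Step 4
Reactants: 6 (1S,5R)-5-methyl-3-oxabicyclo[3.1.0]hexan-2-one
Product: 7 (1S,5R)-5-methyl-3-oxabicyclo[3.1.0]hexan-2-ol (anomeric mixture)
Conditions: iBu2AlH (DIBAL-H, 1.1 equiv), CH2Cl2, −78 °C; Rochelle salt work-up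
Reagents that add atoms: none
Why: partial reduction of the lactone to the lactol, the aluminium hemiacetal being stable at −78 °C.

Step 5
Reactants: 7 (1S,5R)-5-methyl-3-oxabicyclo[3.1.0]hexan-2-ol; 8 2-methylallylmagnesium chloride
Product: 9 1-[(1S,2R)-2-(hydroxymethyl)-2-methylcyclopropyl]-3-methylbut-3-en-1-ol (both carbinol epimers)
Conditions: 8 (3 equiv), THF, 0 °C to rt; aqueous NH4Cl
Reagents that add atoms: 2-methylallylmagnesium chloride (8), C=C(C)C[Mg]Cl
Why: Grignard addition to the hydroxy aldehyde tautomer of the lactol; the new carbinol centre (later C4) is formed without control, which is harmless because it becomes a ketone in step 14.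

Step 6
Reactants: 9 1-[(1S,2R)-2-(hydroxymethyl)-2-methylcyclopropyl]-3-methylbut-3-en-1-ol
Product: 11 (1R,5S)-1-methyl-4-(2-methylprop-2-en-1-yl)-3-oxabicyclo[3.1.0]hexan-2-one (both C4 epimers of the lactone), via lactol 10 (not isolated)
Conditions: TEMPO (10 mol %), PhI(OAc)2 (2.5 equiv), CH2Cl2, rt
Reagents that add atoms: none
Why: oxidative lactonization, in which the oxoammonium oxidant selects the primary alcohol, the aldehyde is captured by the secondary hydroxyl as lactol 10 and oxidized again, moving the acyl oxidation level to the carbon on the methyl-bearing cyclopropane carbon (later C8).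

Step 7
Reactants: 11 (1R,5S)-1-methyl-4-(2-methylprop-2-en-1-yl)-3-oxabicyclo[3.1.0]hexan-2-one; 12 N,O-dimethylhydroxylamine hydrochloride
Product: 13 (1R,2S)-2-(1-hydroxy-3-methylbut-3-en-1-yl)-N-methoxy-N,1-dimethylcyclopropane-1-carboxamide
Conditions: 12 (2 equiv), iPrMgCl (4 equiv), THF, −20 to 0 °C
Reagents that add atoms: N,O-dimethylhydroxylamine hydrochloride (12), CNOC.Cl
Why: aminolysis of the lactone by the magnesium amide of N,O-dimethylhydroxylamine (Weinreb amide formation), which opens the ring without touching the stereocentres.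

Step 8
Reactants: 13 the hydroxy Weinreb amide; 14 tert-butyl(chloro)dimethylsilane
Product: 15 (1R,2S)-2-{1-[(tert-butyldimethylsilyl)oxy]-3-methylbut-3-en-1-yl}-N-methoxy-N,1-dimethylcyclopropane-1-carboxamide
Conditions: 14 (1.5 equiv), imidazole, DMAP (cat.), DMF, rt
Reagents that add atoms: tert-butyl(chloro)dimethylsilane (14), CC(C)(C)[Si](C)(C)Cl
Why: silyl ether formation blocks relactonization and carries the future C4 oxygen through steps 9 to 12.

Step 9
Reactants: 15 the silylated Weinreb amide; 16 vinylmagnesium bromide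
Product: 17 1-[(1R,2S)-2-{1-[(tert-butyldimethylsilyl)oxy]-3-methylbut-3-en-1-yl}-1-methylcyclopropyl]prop-2-en-1-one
Conditions: 16 (2 equiv), THF, −20 to 0 °C; quench into cold aqueous HCl
Reagents that add atoms: vinylmagnesium bromide (16), C=C[Mg]Br
Why: Weinreb ketone synthesis, in which the chelated tetrahedral intermediate prevents a second addition and the acidic quench keeps the released hydroxylamine from adding to the enone.

Step 10
Reactants: 17 the vinyl ketone
Product: 18 (1R,7S)-6-[(tert-butyldimethylsilyl)oxy]-1,4-dimethylbicyclo[5.1.0]oct-3-en-2-one (both C6 epimers)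
Conditions: second-generation Hoveyda–Grubbs catalyst (5 mol %), toluene (5 mM), 80 °C
Reagents that add atoms: none
Why: ring-closing metathesis of the vinyl ketone with the 1,1-disubstituted alkene closes the seven-membered ring as the trisubstituted C6=C7 enone, the cis-cyclopropane holding both chains on one side.

Step 11
Reactants: 18 the bicyclic enone
Product: 19 (1R,2S,7S)-6-[(tert-butyldimethylsilyl)oxy]-1,4-dimethylbicyclo[5.1.0]oct-3-en-2-ol
Conditions: NaBH4, CeCl3·7H2O, MeOH, −78 to −40 °C
Reagents that add atoms: none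
Why: Luche 1,2-reduction, in which the cyclopropane methylene lies over one face of the conjugated, near-bisected cyclopropyl ketone so that hydride should add anti to it, giving the C8 alcohol cis to the methylene (8S in target locants).

Step 12
Reactants: 19 the allylic alcohol; 20 3-methylbutanoyl chloride
Product: 21 (1R,2S,7S)-6-[(tert-butyldimethylsilyl)oxy]-1,4-dimethylbicyclo[5.1.0]oct-3-en-2-yl 3-methylbutanoate
Conditions: 20 (1.5 equiv), pyridine, DMAP (cat.), CH2Cl2, 0 °C to rt
Reagents that add atoms: 3-methylbutanoyl chloride (20), CC(C)CC(=O)Cl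
Why: DMAP-catalysed O-acylation installs the isovalerate of the target with retention at C8.

Step 13
Reactants: 21 the silyl ether ester
Product: 22 (1R,2S,7S)-6-hydroxy-1,4-dimethylbicyclo[5.1.0]oct-3-en-2-yl 3-methylbutanoate
Conditions: Bu4NF, AcOH (1:1), THF, rt to 40 °C
Reagents that add atoms: none
Why: fluoride desilylation buffered by acetic acid, which leaves the allylic ester in place.

Step 14
Reactants: 22 the hydroxy ester
Product: 23 (1R,2S,7S)-1,4-dimethyl-6-oxobicyclo[5.1.0]oct-3-en-2-yl 3-methylbutanoate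
Conditions: nPr4N[RuO4] (TPAP, 5 mol %), N-methylmorpholine N-oxide, 4 Å molecular sieves, CH2Cl2, rt
Reagents that add atoms: none
Why: Ley–Griffith oxidation under neutral conditions gives the cyclopropyl ketone and removes the uncontrolled carbinol centre without moving the β,γ-alkene into conjugation.

Step 15
Reactants: 23 the cyclopropyl ketone; 24 3-methylbut-1-yne
Product: 25 (3aS,8S,8aR)-6,8a-dimethyl-4-oxo-3-(propan-2-yl)-1,3a,4,5,8,8a-hexahydroazulen-8-yl 3-methylbutanoate
Conditions: SmI2 (20 mol %), Sm metal (20 mol %), 24 (5 equiv), THF, 55 °C, sealed tube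
Reagents that add atoms: 3-methylbut-1-yne (24), CC(C)C#C
Why: Electron transfer from divalent samarium to the C4 ketone gives a ketyl whose singly occupied orbital overlaps with the external cyclopropane bond C1–C3a, so this bond cleaves with release of the ring strain and gives a trivalent samarium enolate (C3a=C4–O–Sm) and a primary radical at C1 that stays attached to the quaternary C8a. The C1 radical adds to the terminal carbon of the alkyne (new C1–C2 bond), and the vinyl radical at C3 closes the cyclopentene by 5-exo-trig attack on the enolate carbon C3a (new C3–C3a bond), re-forming a ketyl that returns the electron to trivalent samarium, so that SmI2 turns over. The closest known reaction type is the SmI2-catalysed formal [3+2] cycloaddition of alkyl cyclopropyl ketones, ring-fused ones included, with alkynes, supported by the classical reductive opening of fused β-methyl cyclopropyl ketones at the external bond. C8a is not touched and keeps its configuration, and the new C3a stereocentre is fixed by the three-atom tether, which can reach C3a only from the face where C1 already sits, so the fusion is cis (C3a–H cis to the C8a methyl). The step needs cleavage of the external bond instead of the ring-fusion bond (which would give a tertiary radical and an eight-membered ring), secured by the orbital alignment in the fused bicycle, and addition at the unsubstituted alkyne terminus, secured by the steric preference of the primary radical; the C8 ester is not reduced by SmI2 without additives.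

Step 16
Reactants: 25 the bicyclic dienone
Product: 26 (3aS,4R,8S,8aR)-4-hydroxy-6,8a-dimethyl-3-(propan-2-yl)-1,3a,4,5,8,8a-hexahydroazulen-8-yl 3-methylbutanoate
Conditions: NaBH4, CeCl3·7H2O, MeOH, −78 °C
Reagents that add atoms: none
Why: Luche reduction under non-basic conditions (no drift of the two β,γ-alkenes into conjugation), with hydride expected on the convex face of the cis-fused bicycle (the side of C3a–H and the C8a methyl) because the concave face is covered by the C3 isopropyl group, giving the 4R alcohol.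

Step 17
Reactants: 26 the homoallylic alcohol; 27 4-(chlorocarbonyl)phenyl acetate
Product: 28 (3aS,4R,8S,8aR)-6,8a-dimethyl-8-[(3-methylbutanoyl)oxy]-3-(propan-2-yl)-1,3a,4,5,8,8a-hexahydroazulen-4-yl 4-(acetyloxy)benzoate
Conditions: 27 (2 equiv), pyridine, DMAP (0.5 equiv), CH2Cl2, rt to 40 °C
Reagents that add atoms: 4-(chlorocarbonyl)phenyl acetate (27), CC(=O)Oc1ccc(cc1)C(=O)Cl
Why: DMAP-catalysed acylation of the hindered secondary alcohol by the acid chloride, the phenol being masked as its acetate.

Step 18
Reactants: 28 the diester diene; 29 dioxygen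
Product: 30 (3S,3aS,4R,8S,8aR)-3-hydroxy-6,8a-dimethyl-8-[(3-methylbutanoyl)oxy]-3-(propan-2-yl)-1,2,3,3a,4,5,8,8a-octahydroazulen-4-yl 4-(acetyloxy)benzoate
Conditions: Co(acac)2 (20 mol %), PhSiH3 (2.5 equiv), O2 (1 atm), THF/iPrOH, 0 °C to rt
Reagents that add atoms: dioxygen (29), O=O
Why: Mukaiyama hydration (metal hydride hydrogen-atom transfer, Markovnikov), in which H adds to the unhindered C2, the planar tertiary C3 radical is captured by O2 on the convex face anti to the C4 substituent (3S, OH cis to C3a–H), and the C6=C7 alkene is expected to react more slowly because its CH terminus is flanked by the acyloxy-bearing, neopentyl-type C8.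

Step 19
Reactants: 30 the phenol acetate
Product: 31 (3S,3aS,4R,8S,8aR)-3-hydroxy-6,8a-dimethyl-8-[(3-methylbutanoyl)oxy]-3-(propan-2-yl)-1,2,3,3a,4,5,8,8a-octahydroazulen-4-yl 4-hydroxybenzoate
Conditions: pyrrolidine (2 equiv), CH2Cl2, 0 °C
Reagents that add atoms: none
Why: chemoselective aminolysis of the aryl acetate, which is far more electrophilic than the two esters of secondary alcohols.

**Compound list**

1 | 2-methylprop-2-en-1-ol | C=C(C)CO | starting material
2 | bromoacetyl bromide | BrCC(=O)Br | starting material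
3 | 2-methylprop-2-en-1-yl bromoacetate | C=C(C)COC(=O)CBr | intermediate
4 | N,N'-ditosylhydrazine | Cc1ccc(cc1)S(=O)(=O)NNS(=O)(=O)c1ccc(C)cc1 | starting material
5 | 2-methylprop-2-en-1-yl diazoacetate | C=C(C)COC(=O)C=[N+]=[N-] | intermediate
6 | (1S,5R)-5-methyl-3-oxabicyclo[3.1.0]hexan-2-one | O=C1OC[C@]2(C)C[C@H]12 | intermediate
7 | (1S,5R)-5-methyl-3-oxabicyclo[3.1.0]hexan-2-ol (anomers) | OC1OC[C@]2(C)C[C@H]12 | intermediate
8 | 2-methylallylmagnesium chloride | C=C(C)C[Mg]Cl | starting material
9 | 1-[(1S,2R)-2-(hydroxymethyl)-2-methylcyclopropyl]-3-methylbut-3-en-1-ol (carbinol epimers) | OC[C@]1(C)C[C@@H]1C(O)CC(C)=C | intermediate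
10 | (1R,5S)-1-methyl-4-(2-methylprop-2-en-1-yl)-3-oxabicyclo[3.1.0]hexan-2-ol | OC1OC(CC(C)=C)[C@H]2C[C@@]12C | intermediate
11 | (1R,5S)-1-methyl-4-(2-methylprop-2-en-1-yl)-3-oxabicyclo[3.1.0]hexan-2-one (C4 epimers) | O=C1OC(CC(C)=C)[C@H]2C[C@@]12C | intermediate
12 | N,O-dimethylhydroxylamine hydrochloride | CNOC.Cl | starting material
13 | (1R,2S)-2-(1-hydroxy-3-methylbut-3-en-1-yl)-N-methoxy-N,1-dimethylcyclopropane-1-carboxamide | CON(C)C(=O)[C@]1(C)C[C@@H]1C(O)CC(C)=C | intermediate
14 | tert-butyl(chloro)dimethylsilane | CC(C)(C)[Si](C)(C)Cl | starting material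
15 | (1R,2S)-2-{1-[(tert-butyldimethylsilyl)oxy]-3-methylbut-3-en-1-yl}-N-methoxy-N,1-dimethylcyclopropane-1-carboxamide | CON(C)C(=O)[C@]1(C)C[C@@H]1C(CC(C)=C)O[Si](C)(C)C(C)(C)C | intermediate
16 | vinylmagnesium bromide | C=C[Mg]Br | starting material
17 | 1-[(1R,2S)-2-{1-[(tert-butyldimethylsilyl)oxy]-3-methylbut-3-en-1-yl}-1-methylcyclopropyl]prop-2-en-1-one | C=CC(=O)[C@]1(C)C[C@@H]1C(CC(C)=C)O[Si](C)(C)C(C)(C)C | intermediate
18 | (1R,7S)-6-[(tert-butyldimethylsilyl)oxy]-1,4-dimethylbicyclo[5.1.0]oct-3-en-2-one | CC1=CC(=O)[C@]2(C)C[C@@H]2C(O[Si](C)(C)C(C)(C)C)C1 | intermediate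
19 | (1R,2S,7S)-6-[(tert-butyldimethylsilyl)oxy]-1,4-dimethylbicyclo[5.1.0]oct-3-en-2-ol | CC1=C[C@H](O)[C@]2(C)C[C@@H]2C(O[Si](C)(C)C(C)(C)C)C1 | intermediate
20 | 3-methylbutanoyl chloride | CC(C)CC(=O)Cl | starting material
21 | (1R,2S,7S)-6-[(tert-butyldimethylsilyl)oxy]-1,4-dimethylbicyclo[5.1.0]oct-3-en-2-yl 3-methylbutanoate | CC1=C[C@H](OC(=O)CC(C)C)[C@]2(C)C[C@@H]2C(O[Si](C)(C)C(C)(C)C)C1 | intermediate
22 | (1R,2S,7S)-6-hydroxy-1,4-dimethylbicyclo[5.1.0]oct-3-en-2-yl 3-methylbutanoate | CC1=C[C@H](OC(=O)CC(C)C)[C@]2(C)C[C@@H]2C(O)C1 | intermediate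
23 | (1R,2S,7S)-1,4-dimethyl-6-oxobicyclo[5.1.0]oct-3-en-2-yl 3-methylbutanoate | CC1=C[C@H](OC(=O)CC(C)C)[C@]2(C)C[C@@H]2C(=O)C1 | intermediate
24 | 3-methylbut-1-yne | CC(C)C#C | starting material
25 | (3aS,8S,8aR)-6,8a-dimethyl-4-oxo-3-(propan-2-yl)-1,3a,4,5,8,8a-hexahydroazulen-8-yl 3-methylbutanoate | CC1=C[C@H](OC(=O)CC(C)C)[C@]2(C)CC=C(C(C)C)[C@@H]2C(=O)C1 | intermediate
26 | (3aS,4R,8S,8aR)-4-hydroxy-6,8a-dimethyl-3-(propan-2-yl)-1,3a,4,5,8,8a-hexahydroazulen-8-yl 3-methylbutanoate | CC1=C[C@H](OC(=O)CC(C)C)[C@]2(C)CC=C(C(C)C)[C@@H]2[C@H](O)C1 | intermediate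
27 | 4-(chlorocarbonyl)phenyl acetate | CC(=O)Oc1ccc(cc1)C(=O)Cl | starting material
28 | (3aS,4R,8S,8aR)-6,8a-dimethyl-8-[(3-methylbutanoyl)oxy]-3-(propan-2-yl)-1,3a,4,5,8,8a-hexahydroazulen-4-yl 4-(acetyloxy)benzoate | CC1=C[C@H](OC(=O)CC(C)C)[C@]2(C)CC=C(C(C)C)[C@@H]2[C@H](OC(=O)c2ccc(OC(C)=O)cc2)C1 | intermediate
29 | dioxygen | O=O | starting material
30 | (3S,3aS,4R,8S,8aR)-3-hydroxy-6,8a-dimethyl-8-[(3-methylbutanoyl)oxy]-3-(propan-2-yl)-1,2,3,3a,4,5,8,8a-octahydroazulen-4-yl 4-(acetyloxy)benzoate | CC1=C[C@H](OC(=O)CC(C)C)[C@]2(C)CC[C@](O)(C(C)C)[C@@H]2[C@H](OC(=O)c2ccc(OC(C)=O)cc2)C1 | intermediate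
31 | (3S,3aS,4R,8S,8aR)-3-hydroxy-6,8a-dimethyl-8-[(3-methylbutanoyl)oxy]-3-(propan-2-yl)-1,2,3,3a,4,5,8,8a-octahydroazulen-4-yl 4-hydroxybenzoate | CC1=C[C@H](OC(=O)CC(C)C)[C@]2(C)CC[C@](O)(C(C)C)[C@@H]2[C@H](OC(=O)c2ccc(O)cc2)C1 | target

**Step count and risks**

Total step count: 19. Longest linear sequence: 19 steps (the route is linear from 1).

Steps most likely to fail:

1. Step 15. What may go wrong: cleavage of the ring-fusion cyclopropane bond in competition with the external one; slow capture of the neopentyl-type primary radical by an unactivated alkyne; 1,5-hydrogen transfer from C8–H to the vinyl radical before ring closure; or drift of the C6=C7 double bond into conjugation through the samarium enolate. Fallback (sets out from 23, returns at 25): the cyclopropane is opened in a separate polar step and the two bonds are made one at a time. Me3SiI (CH2Cl2, −78 °C, Et3N quench) should open the activated cyclopropane by iodide attack at the methylene carbon and give (1S,7R)-7-(iodomethyl)-3,7-dimethyl-5-[(trimethylsilyl)oxy]cyclohepta-2,5-dien-1-yl 3-methylbutanoate F1. Radical alkynylation of the primary iodide with 3-methylbut-1-yn-1-yl trifluoromethyl sulfone (AIBN, benzene, 80 °C) should give (1S,7R)-3,7-dimethyl-7-(4-methylpent-2-yn-1-yl)-5-[(trimethylsilyl)oxy]cyclohepta-2,5-dien-1-yl 3-methylbutanoate F2. Gold-catalysed 5-endo-dig carbocyclization of the silyl enol ether onto the alkyne (Ph3PAuCl/AgBF4, CH2Cl2/MeOH, rt; Conia-ene type) should then close the cis-fused cyclopentene and release ketone 25.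

2. Step 18. What may go wrong: hydrogen-atom transfer to the C6=C7 alkene in competition with the cyclopentene, or oxygen capture on the concave face. Fallback (sets out from 28, returns at 30): the oxygen is delivered by electrophilic epoxidation and the hydrogen by a separate reduction. mCPBA (NaHCO3, CH2Cl2, 0 °C) should epoxidize the cyclopentene selectively, because the cycloheptene alkene is deactivated by its allylic ester, and from the convex face, giving the 2,3-epoxide of 28 with the oxirane oxygen on the face of C3a–H F3. Sodium phenylselenide (PhSeSePh/NaBH4, THF/EtOH, 0 °C) should open it at the less hindered C2 and give the 2-(phenylselanyl) derivative of 30 with selenium trans to the C3 hydroxyl F4. Bu3SnH/AIBN (toluene, 80 °C) should remove the selenium to give 30.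

3. Step 11. What may go wrong: poor facial selectivity of hydride delivery; attack syn to the cyclopropane methylene would give the C8 epimer. Fallback (sets out from 15, returns at 21): C8 is set by catalyst control before the ring is closed. Lithium (trimethylsilyl)acetylide (THF, −78 °C) should convert 15 into 1-[(1R,2S)-2-{1-[(tert-butyldimethylsilyl)oxy]-3-methylbut-3-en-1-yl}-1-methylcyclopropyl]-3-(trimethylsilyl)prop-2-yn-1-one F5. Noyori transfer hydrogenation with RuCl(p-cymene)[(R,R)-TsDPEN] in iPrOH, in which the alkynyl group takes the place of the aryl group of an aryl ketone, should give the (1R)-configured 3-(trimethylsilyl)prop-2-yn-1-ol F6. K2CO3/MeOH should give the terminal (1S)-prop-2-yn-1-ol F7 (same spatial arrangement; the descriptor changes with the priorities). Semihydrogenation (H2, Lindlar catalyst (Pd on CaCO3 poisoned with Pb(OAc)2), quinoline, EtOAc) should give the (1S)-prop-2-en-1-ol F8. Acylation with 20 (pyridine, DMAP) should give the (1S)-allylic 3-methylbutanoate F9. Ring-closing metathesis (second-generation Hoveyda–Grubbs catalyst, toluene, 80 °C) should then give 21.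

**Further compounds**

F1 | step 15 | (1S,7R)-7-(iodomethyl)-3,7-dimethyl-5-[(trimethylsilyl)oxy]cyclohepta-2,5-dien-1-yl 3-methylbutanoate | CC1=C[C@H](OC(=O)CC(C)C)[C@](C)(CI)C=C(O[Si](C)(C)C)C1
F2 | step 15 | (1S,7R)-3,7-dimethyl-7-(4-methylpent-2-yn-1-yl)-5-[(trimethylsilyl)oxy]cyclohepta-2,5-dien-1-yl 3-methylbutanoate | CC1=C[C@H](OC(=O)CC(C)C)[C@](C)(CC#CC(C)C)C=C(O[Si](C)(C)C)C1
F3 | step 18 | 2,3-epoxide of 28, oxirane oxygen on the face of C3a–H | CC1=C[C@H](OC(=O)CC(C)C)[C@]2(C)C[C@H]3O[C@@]3(C(C)C)[C@@H]2[C@H](OC(=O)c2ccc(OC(C)=O)cc2)C1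
F4 | step 18 | 2-(phenylselanyl) derivative of 30, selenium trans to the C3 hydroxyl | CC1=C[C@H](OC(=O)CC(C)C)[C@]2(C)C[C@H]([Se]c3ccccc3)[C@](O)(C(C)C)[C@@H]2[C@H](OC(=O)c2ccc(OC(C)=O)cc2)C1
F5 | step 11 | 1-[(1R,2S)-2-{1-[(tert-butyldimethylsilyl)oxy]-3-methylbut-3-en-1-yl}-1-methylcyclopropyl]-3-(trimethylsilyl)prop-2-yn-1-one | C[Si](C)(C)C#CC(=O)[C@]1(C)C[C@@H]1C(CC(C)=C)O[Si](C)(C)C(C)(C)C
F6 | step 11 | (1R)-1-[(1R,2S)-2-{1-[(tert-butyldimethylsilyl)oxy]-3-methylbut-3-en-1-yl}-1-methylcyclopropyl]-3-(trimethylsilyl)prop-2-yn-1-ol | C[Si](C)(C)C#C[C@H](O)[C@]1(C)C[C@@H]1C(CC(C)=C)O[Si](C)(C)C(C)(C)C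
F7 | step 11 | (1S)-1-[(1R,2S)-2-{1-[(tert-butyldimethylsilyl)oxy]-3-methylbut-3-en-1-yl}-1-methylcyclopropyl]prop-2-yn-1-ol | C#C[C@H](O)[C@]1(C)C[C@@H]1C(CC(C)=C)O[Si](C)(C)C(C)(C)C
F8 | step 11 | (1S)-1-[(1R,2S)-2-{1-[(tert-butyldimethylsilyl)oxy]-3-methylbut-3-en-1-yl}-1-methylcyclopropyl]prop-2-en-1-ol | C=C[C@H](O)[C@]1(C)C[C@@H]1C(CC(C)=C)O[Si](C)(C)C(C)(C)C
F9 | step 11 | (1S)-1-[(1R,2S)-2-{1-[(tert-butyldimethylsilyl)oxy]-3-methylbut-3-en-1-yl}-1-methylcyclopropyl]prop-2-en-1-yl 3-methylbutanoate | C=C[C@H](OC(=O)CC(C)C)[C@]1(C)C[C@@H]1C(CC(C)=C)O[Si](C)(C)C(C)(C)C
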